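**Retrosynthetic overview** (labdane numbering: ring A = C1–C5, C10; ring B = C5–C10; C17 on C8, C18/C19 on C4, C20 on C10; target = (3S,5S,9R,10S), ent-labdane series)
1. C9–C11 is cut last: the (E)-C11–C16 chain is added as an organocerium reagent to a C9 ketone; oxidative 1,3-transposition, Li/NH3 reduction (sets C9) and reduction of a C7 enol triflate then place H9 and C7=C8.
2. The ring A ketol (C2=O, C3–OH syn to C20) is unveiled at the very end from a 2-silyloxy-1-en-3-one by hydride delivery to C3 anti to C20. This is needed because Rubottom oxidation of the C2–C3 silyl enol ether puts oxygen on C3 from the wrong face, so the 2,3-diol is carried through and re-oxidised to the diosphenol.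
3. The C6 oxygen of an ene-dione is removed by Luche reduction, acetylation and SmI2.
4. Feature the strategy rests on: ring B (C5–C10) with methyls C17 on C8 and C20 on C10 is 2,6-dimethyl-1,4-benzoquinone, and C1–C4 with the geminal methyls on C4 is the silyl dienol ether of mesityl oxide (its carbonyl carbon becomes C2). An enantioselective [4+2] forms C1–C10 and C4–C5, and C5 is then equilibrated to the trans fusion.
5. Ring order: ring B is bought as the quinone, ring A is closed onto it in the key step, and no further ring is formed.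

Key step: step 2

Assumption: the (S)-catalyst is taken, from the usual binding model (boron on the C6 carbonyl lone pair syn to C5–H, one phenyl shielding a face of C5=C10), to give the C10 configuration drawn for 5 and 6; if the sense proves opposite, the (R)-catalyst from (R)-diphenylprolinol is used instead.

**Step 1**
Reactants: 1 mesityl oxide
Product: 3 2-(tert-butyldimethylsilyloxy)-4-methylpenta-1,3-diene, via lithium dienolate 2 (not isolated)
Conditions: LiN(iPr)2, THF, −78 °C; TBSCl, DMPU, −78 → 0 °C
Reagents that add atoms: tert-butyldimethylsilyl chloride, CC(C)(C)[Si](C)(C)Cl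
Why: Kinetic deprotonation of the enone at the acetyl methyl gives the cross-conjugated dienolate, which is O-silylated (silyl enol ether formation); no stereocenter is formed.

**Step 2**
Reactants: 3 2-(tert-butyldimethylsilyloxy)-4-methylpenta-1,3-diene; 4 2,6-dimethyl-1,4-benzoquinone
Product: 6 trans-fused 2-silyloxy-2,7-diene-6,9-dione (H5 anti to C20), via cis-fused adduct 5 (not isolated)
Conditions: N-protonated (S)-B-(o-tolyl)oxazaborolidine from (S)-α,α-diphenylprolinol as its bis(trifluoromethanesulfonyl)imide salt (20 mol %), CH2Cl2, −78 → −40 °C; then DBU, −40 → 0 °C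
Reagents that add atoms: none
Why: Coordination of the cationic boron to O6 (the carbonyl between the two ring C–H positions, held by a C5–H···O contact to the catalyst oxygen) activates C5=C10 as an acceptor whose electrophilic site is C10, so bond formation should be highly asynchronous, C1 of the silyl dienol ether attacking C10 ahead of C4–C5 closure, and may at the limit pass through a silyloxyallyl cation/boron enolate pair that collapses to the same adduct. The closest known reaction type is the oxazaborolidinium-catalysed Diels–Alder reaction of substituted benzoquinones with 2-silyloxybutadienes, supported by Lewis-acid cycloadditions of hindered 2-silyloxydienes. Ring A closes as a six-membered carbocycle by [4+2] cycloaddition onto the preformed ring B (a 6-endo closure if the second bond forms stepwise). C10 is set by the catalyst, whose phenyl group covers one face of the bound C5=C10 bond; C5 is first set cis by the suprafacial addition and is then inverted by DBU through the C5–C6 enolate, the trans-decalin being the expected thermodynamic product. The step needs C1 on C10 and not on C5, which is secured by binding at the unflanked C6 carbonyl (C10 is its β-carbon) and by the polarisation of the silyloxydiene, and it needs one enantioface, which the catalyst supplies; endo and exo paths give the same product because neither diene terminus is stereogenic, and the quaternary C10 blocks aromatisation.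

**Step 3**
Reactants: 6 trans-fused 2-silyloxy-2,7-diene-6,9-dione
Product: 7 6-hydroxy-2-silyloxy-2,7-dien-9-one (6-OH syn to C20)
Conditions: NaBH4, CeCl3·7H2O, MeOH–THF, −78 °C
Reagents that add atoms: none
Why: Luche 1,2-reduction should pick the C6 carbonyl, which lies between two C–H carbons, over the C9 carbonyl shielded by the C8 methyl and quaternary C10, with hydride arriving on the H5 face (away from C20 and the axial C4 methyl) so that the new C6–OH is syn to C20, a centre erased in step 5; the hindered silyl enol ether should survive the short cold exposure.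

**Step 4**
Reactants: 7 6-hydroxy-2-silyloxy-2,7-dien-9-one
Product: 8 6-acetoxy-2-silyloxy-2,7-dien-9-one
Conditions: Ac2O, DMAP, Et3N, CH2Cl2, 40 °C
Reagents that add atoms: acetic anhydride, CC(=O)OC(C)=O
Why: DMAP-catalysed acyl transfer turns the γ-hydroxyl of the enone into a reducible leaving group; warming is planned because this hydroxyl is flanked by C20 and the axial C4 methyl.

**Step 5**
Reactants: 8 6-acetoxy-2-silyloxy-2,7-dien-9-one
Product: 11 2-silyloxy-2,7-dien-9-one, via samarium dienolate 9 (not isolated), via deconjugated enone 10 (not isolated)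
Conditions: SmI2, THF–MeOH, −78 °C; then DBU, 23 °C
Reagents that add atoms: none
Why: SmI2 reductive cleavage of a γ-acyloxy enone: two electron transfers give the C9 ketyl/allyl anion, which expels acetate to the dienolate, methanol protonates it mainly at C8, and DBU moves the double bond into conjugation, so the transient C8 centre (either epimer) is of no consequence.

**Step 6**
Reactants: 11 2-silyloxy-2,7-dien-9-one
Product: 13 3-(tert-butyldimethylsilyloxy)-7-ene-2,9-dione (O3 anti to C20), via silyloxy epoxide 12 (not isolated)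
Conditions: mCPBA, NaHCO3, CH2Cl2, −20 → 0 °C
Reagents that add atoms: 3-chloroperoxybenzoic acid, OOC(=O)c1cccc(Cl)c1
Why: Rubottom oxidation: the peracid should epoxidise only the electron-rich silyl enol ether (the enone alkene is electron-poor) from the face away from C20 and the axial C4 methyl, and 1,4-silyl migration opens the epoxide to the α-silyloxy ketone, which fixes oxygen at C3 and not C1; the C3 configuration set here is provisional and is erased in step 19.

**Step 7**
Reactants: 13 3-silyloxy-7-ene-2,9-dione
Product: 14 2-hydroxy-3-silyloxy-7-en-9-one (2-OH syn to C20)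
Conditions: NaBH4, MeOH–CH2Cl2 (1:1), −78 °C
Reagents that add atoms: none
Why: NaBH4 in cold MeOH–CH2Cl2 reduces a saturated ketone in preference to a conjugated enone, so only the C2 carbonyl should react, hydride coming from the face away from the two syn-axial methyls (C2–OH syn to C20, again a provisional centre).

**Step 8**
Reactants: 14 2-hydroxy-3-silyloxy-7-en-9-one
Product: 15 2-(triethylsilyloxy)-3-(tert-butyldimethylsilyloxy)-7-en-9-one
Conditions: TESOTf, 2,6-lutidine, CH2Cl2, 0 → 23 °C
Reagents that add atoms: triethylsilyl triflate, CC[Si](CC)(CC)OS(=O)(=O)C(F)(F)F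
Why: Silylation with the small, reactive silyl triflate masks the hindered C2 hydroxyl against the organometallic, chromium and dissolving-metal steps that follow.

**Step 9**
Reactants: 16 4-(tert-butyldimethylsilyloxy)but-1-yne
Product: 18 (E)-5-(tert-butyldimethylsilyloxy)-3-methylpent-2-en-1-ol, via alkenylalane 17 (not isolated)
Conditions: Me3Al, Cp2ZrCl2, CH2Cl2, 0 → 23 °C; then n-BuLi, THF, −78 °C; (CH2O)n, −78 → 23 °C
Reagents that add atoms: trimethylaluminium, C[Al](C)C; formaldehyde (from paraformaldehyde), C=O
Why: Zirconium-catalysed carboalumination (Negishi) adds methyl and aluminium syn across the terminal alkyne with methyl on the internal carbon, and the derived aluminate is hydroxymethylated with retention, which sets the E geometry of C13=C14.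

**Step 10**
Reactants: 18 (E)-5-(tert-butyldimethylsilyloxy)-3-methylpent-2-en-1-ol
Product: 19 bis-silyl ether (C15–OTIPS, C11–OTBS)
Conditions: TIPSCl, imidazole, DMF, 23 °C
Reagents that add atoms: triisopropylsilyl chloride, CC(C)[Si](Cl)(C(C)C)C(C)C
Why: Standard silylation of the primary allylic alcohol with a group that tolerates alkyllithium, chromium and lithium–ammonia conditions.

**Step 11**
Reactants: 19 bis-silyl ether
Product: 20 (E)-3-methyl-5-(triisopropylsilyloxy)pent-3-en-1-ol
Conditions: PPTS, MeOH, 23 °C
Reagents that add atoms: none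
Why: Acid-catalysed methanolysis removes the primary tert-butyldimethylsilyl ether much faster than the bulkier triisopropylsilyl ether.

**Step 12**
Reactants: 20 (E)-3-methyl-5-(triisopropylsilyloxy)pent-3-en-1-ol
Product: 21 (E)-(5-iodo-3-methylpent-2-enyloxy)triisopropylsilane
Conditions: I2, PPh3, imidazole, CH2Cl2, 0 °C
Reagents that add atoms: iodine, II
Why: Appel-type iodination of the primary alcohol through its alkoxyphosphonium salt, with SN2 displacement by iodide.

**Step 13**
Reactants: 21 (E)-(5-iodo-3-methylpent-2-enyloxy)triisopropylsilane; 15 2-(triethylsilyloxy)-3-(tert-butyldimethylsilyloxy)-7-en-9-one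
Product: 24 C9 tertiary allylic alcohol carrying the full side chain (9-OH syn to C20), via organolithium 22 (not isolated), via organocerium 23 (not isolated)
Conditions: 21, t-BuLi, Et2O–pentane, −78 °C; CeCl3, THF, −78 °C; then 15, −78 → −40 °C
Reagents that add atoms: none
Why: Iodine–lithium exchange and transmetalation give a weakly basic organocerium reagent that should add 1,2 to the hindered enone carbonyl, which has no α-hydrogen, from the face away from C20; the C9 carbinol configuration is lost in the next step.

**Step 14**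
Reactants: 24 C9 tertiary allylic alcohol
Product: 25 8-en-7-one with the side chain on C9
Conditions: pyridinium chlorochromate (C5H5NH[CrO3Cl]), NaOAc, 4 Å MS, CH2Cl2, 23 °C
Reagents that add atoms: pyridinium chlorochromate, [O-][Cr](=O)(=O)Cl.c1cc[nH+]cc1
Why: Babler–Dauben oxidative transposition: the tertiary allylic chromate ester undergoes a [3,3] shift to C7 and is oxidised to the 8-en-7-one, which moves oxygen from C9 to C7 and leaves the chain on C9.

**Step 15**
Reactants: 25 8-en-7-one
Product: 27 7-en-7-yl triflate (H9 anti to C20), via lithium enolate 26 (not isolated)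
Conditions: Li, NH3–THF, t-BuOH (1 equiv), −78 °C; NH3 evaporated; PhNTf2, THF, −78 → 0 °C
Reagents that add atoms: N-phenylbis(trifluoromethanesulfonimide), O=S(=O)(N(c1ccccc1)S(=O)(=O)C(F)(F)F)C(F)(F)F
Why: Dissolving-metal reduction of the enone should protonate the β-carbon C9 axially, on the face away from C20, giving H9 anti and the side chain syn to C20 (the equatorial, more stable arrangement), and the regiodefined C7–C8 enolate is trapped as its triflate.

**Step 16**
Reactants: 27 7-en-7-yl triflate
Product: 28 2-(triethylsilyloxy)-3-(tert-butyldimethylsilyloxy)-15-(triisopropylsilyloxy)labda-7,13E-diene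
Conditions: Pd(OAc)2, PPh3, HCO2H, n-Bu3N, DMF, 60 °C
Reagents that add atoms: none
Why: Palladium-catalysed formate reduction of the enol triflate (oxidative addition, formate-to-hydride exchange, reductive elimination) replaces OTf by H and leaves the C7=C8 bond where the enolate was.

**Step 17**
Reactants: 28 tris-silyl ether
Product: 29 labda-7,13E-diene-2,3,15-triol (2-OH syn and 3-OH anti to C20)
Conditions: Bu4NF, THF, 50 °C
Reagents that add atoms: none
Why: Fluoride cleaves all three silyl ethers (Si–F bond formation), the hindered ring A ethers needing warming; no base-sensitive group is present at this stage.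

**Step 18**
Reactants: 29 triol
Product: 30 15-acetoxy-labda-7,13E-diene-2,3-diol
Conditions: Ac2O, pyridine, CH2Cl2, 0 °C
Reagents that add atoms: acetic anhydride, CC(=O)OC(C)=O
Why: Acylation should discriminate the primary allylic C15 hydroxyl from the two axial, hindered ring A hydroxyls.

**Step 19**
Reactants: 30 15-acetoxy-2,3-diol
Product: 32 diosphenol (2-hydroxy-1-en-3-one), via 2,3-dione 31 (not isolated)
Conditions: (COCl)2, DMSO, CH2Cl2, −78 °C; Et3N, −78 → 0 °C
Reagents that add atoms: none
Why: Swern oxidation converts the vicinal diol into the 1,2-dione without C–C cleavage, and the dione enolises in the only direction open to it (towards C1, C4 being quaternary); both provisional centres C2 and C3 are erased.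

**Step 20**
Reactants: 32 diosphenol
Product: 33 2-(triethylsilyloxy)-1-en-3-one
Conditions: TESCl, imidazole, DMF, 0 °C
Reagents that add atoms: triethylsilyl chloride, CC[Si](Cl)(CC)CC
Why: O-Silylation of the acidic enol gives a 2-silyloxy enone in which C2 is masked at the ketone oxidation level and only C3 remains a carbonyl.

**Step 21**
Reactants: 33 2-(triethylsilyloxy)-1-en-3-one
Product: 35 (3S,5S,9R,10S)-3-hydroxy-2-oxolabda-7,13E-dien-15-yl acetate, via hydroxy silyl enol ether 34 (not isolated)
Conditions: NaBH4, CeCl3·7H2O, MeOH, −40 °C; acetone; then 1 M HCl, THF, 0 °C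
Reagents that add atoms: none
Why: Luche 1,2-reduction should deliver hydride to C3 from the face away from C20 and the axial C4 methyl, placing the C3 hydroxyl syn to C20 as required, and mild acid then hydrolyses the silyl enol ether to the C2 ketone after excess hydride has been quenched, so the ketol is neither over-reduced nor transposed.

**Compound list**
1 | mesityl oxide (4-methylpent-3-en-2-one) | CC(C)=CC(C)=O | starting material
2 | lithium 4-methylpenta-1,3-dien-2-olate | [Li]OC(=C)C=C(C)C | intermediate
3 | 2-(tert-butyldimethylsilyloxy)-4-methylpenta-1,3-diene | C=C(O[Si](C)(C)C(C)(C)C)C=C(C)C | intermediate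
4 | 2,6-dimethyl-1,4-benzoquinone | CC1=CC(=O)C=C(C)C1=O | starting material
5 | cis-fused Diels–Alder adduct, 2-silyloxy-2,7-diene-6,9-dione (H5 syn to C20) | O=C1C(C)=CC(=O)[C@H]2C(C)(C)C=C(O[Si](C)(C)C(C)(C)C)C[C@@]12C | intermediate
6 | trans-fused 2-(tert-butyldimethylsilyloxy)-2,7-diene-6,9-dione (H5 anti to C20) | O=C1C(C)=CC(=O)[C@@H]2C(C)(C)C=C(O[Si](C)(C)C(C)(C)C)C[C@@]12C | intermediate
7 | 6-hydroxy-2-silyloxy-2,7-dien-9-one (6-OH syn to C20) | O=C1C(C)=C[C@H](O)[C@@H]2C(C)(C)C=C(O[Si](C)(C)C(C)(C)C)C[C@@]12C | intermediate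
8 | 6-acetoxy-2-silyloxy-2,7-dien-9-one | O=C1C(C)=C[C@H](OC(C)=O)[C@@H]2C(C)(C)C=C(O[Si](C)(C)C(C)(C)C)C[C@@]12C | intermediate
9 | diiodosamarium 2-silyloxy-2,6,8-trien-9-olate (trivalent samarium dienolate) | I[Sm](I)OC1=C(C)C=C[C@@H]2C(C)(C)C=C(O[Si](C)(C)C(C)(C)C)C[C@@]12C | intermediate
10 | 2-silyloxy-2,6-dien-9-one (deconjugated, H8 anti to C20 expected) | O=C1[C@H](C)C=C[C@@H]2C(C)(C)C=C(O[Si](C)(C)C(C)(C)C)C[C@@]12C | intermediate
11 | 2-(tert-butyldimethylsilyloxy)-2,7-dien-9-one | O=C1C(C)=CC[C@@H]2C(C)(C)C=C(O[Si](C)(C)C(C)(C)C)C[C@@]12C | intermediate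
12 | 2,3-epoxy-2-silyloxy-7-en-9-one (epoxide anti to C20) | O=C1C(C)=CC[C@@H]2C(C)(C)[C@H]3O[C@@]3(O[Si](C)(C)C(C)(C)C)C[C@@]12C | intermediate
13 | 3-(tert-butyldimethylsilyloxy)-7-ene-2,9-dione (O3 anti to C20) | O=C1C(C)=CC[C@@H]2C(C)(C)[C@@H](O[Si](C)(C)C(C)(C)C)C(=O)C[C@@]12C | intermediate
14 | 2-hydroxy-3-(tert-butyldimethylsilyloxy)-7-en-9-one (2-OH syn to C20) | O=C1C(C)=CC[C@@H]2C(C)(C)[C@@H](O[Si](C)(C)C(C)(C)C)[C@H](O)C[C@@]12C | intermediate
15 | 2-(triethylsilyloxy)-3-(tert-butyldimethylsilyloxy)-7-en-9-one | O=C1C(C)=CC[C@@H]2C(C)(C)[C@@H](O[Si](C)(C)C(C)(C)C)[C@H](O[Si](CC)(CC)CC)C[C@@]12C | intermediate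
16 | 4-(tert-butyldimethylsilyloxy)but-1-yne | C#CCCO[Si](C)(C)C(C)(C)C | starting material
17 | (E)-[4-(tert-butyldimethylsilyloxy)-2-methylbut-1-enyl]dimethylalane | C[Al](C)/C=C(\C)CCO[Si](C)(C)C(C)(C)C | intermediate
18 | (E)-5-(tert-butyldimethylsilyloxy)-3-methylpent-2-en-1-ol | OC/C=C(\C)CCO[Si](C)(C)C(C)(C)C | intermediate
19 | (E)-1-(triisopropylsilyloxy)-5-(tert-butyldimethylsilyloxy)-3-methylpent-2-ene | CC(C)[Si](OC/C=C(\C)CCO[Si](C)(C)C(C)(C)C)(C(C)C)C(C)C | intermediate
20 | (E)-3-methyl-5-(triisopropylsilyloxy)pent-3-en-1-ol | CC(C)[Si](OC/C=C(\C)CCO)(C(C)C)C(C)C | intermediate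
21 | (E)-(5-iodo-3-methylpent-2-enyloxy)triisopropylsilane | CC(C)[Si](OC/C=C(\C)CCI)(C(C)C)C(C)C | intermediate
22 | (E)-[3-methyl-5-(triisopropylsilyloxy)pent-3-enyl]lithium | CC(C)[Si](OC/C=C(\C)CC[Li])(C(C)C)C(C)C | intermediate
23 | (E)-[3-methyl-5-(triisopropylsilyloxy)pent-3-enyl]cerium dichloride | CC(C)[Si](OC/C=C(\C)CC[Ce](Cl)Cl)(C(C)C)C(C)C | intermediate
24 | 9-hydroxy-2-(triethylsilyloxy)-3-(tert-butyldimethylsilyloxy)-15-(triisopropylsilyloxy)labda-7,13E-diene (9-OH syn to C20) | CC(C)[Si](OC/C=C(\C)CC[C@@]1(O)C(C)=CC[C@@H]2C(C)(C)[C@@H](O[Si](C)(C)C(C)(C)C)[C@H](O[Si](CC)(CC)CC)C[C@@]12C)(C(C)C)C(C)C | intermediate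
25 | 2-(triethylsilyloxy)-3-(tert-butyldimethylsilyloxy)-15-(triisopropylsilyloxy)labda-8,13E-dien-7-one | CC(C)[Si](OC/C=C(\C)CCC1=C(C)C(=O)C[C@@H]2C(C)(C)[C@@H](O[Si](C)(C)C(C)(C)C)[C@H](O[Si](CC)(CC)CC)C[C@@]12C)(C(C)C)C(C)C | intermediate
26 | lithium labda-7,13E-dien-7-olate, tris-silyl ether (H9 anti to C20) | CC(C)[Si](OC/C=C(\C)CC[C@@H]1C(C)=C(O[Li])C[C@@H]2C(C)(C)[C@@H](O[Si](C)(C)C(C)(C)C)[C@H](O[Si](CC)(CC)CC)C[C@@]12C)(C(C)C)C(C)C | intermediate
27 | labda-7,13E-dien-7-yl triflate, tris-silyl ether | CC(C)[Si](OC/C=C(\C)CC[C@@H]1C(C)=C(OS(=O)(=O)C(F)(F)F)C[C@@H]2C(C)(C)[C@@H](O[Si](C)(C)C(C)(C)C)[C@H](O[Si](CC)(CC)CC)C[C@@]12C)(C(C)C)C(C)C | intermediate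
28 | 2-(triethylsilyloxy)-3-(tert-butyldimethylsilyloxy)-15-(triisopropylsilyloxy)labda-7,13E-diene | CC(C)[Si](OC/C=C(\C)CC[C@@H]1C(C)=CC[C@@H]2C(C)(C)[C@@H](O[Si](C)(C)C(C)(C)C)[C@H](O[Si](CC)(CC)CC)C[C@@]12C)(C(C)C)C(C)C | intermediate
29 | labda-7,13E-diene-2,3,15-triol (2-OH syn, 3-OH anti to C20) | OC/C=C(\C)CC[C@@H]1C(C)=CC[C@@H]2C(C)(C)[C@@H](O)[C@H](O)C[C@@]12C | intermediate
30 | 2,3-dihydroxylabda-7,13E-dien-15-yl acetate | CC(=O)OC/C=C(\C)CC[C@@H]1C(C)=CC[C@@H]2C(C)(C)[C@@H](O)[C@H](O)C[C@@]12C | intermediate
31 | 2,3-dioxolabda-7,13E-dien-15-yl acetate | CC(=O)OC/C=C(\C)CC[C@@H]1C(C)=CC[C@@H]2C(C)(C)C(=O)C(=O)C[C@@]12C | intermediate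
32 | 2-hydroxy-3-oxolabda-1,7,13E-trien-15-yl acetate (diosphenol) | CC(=O)OC/C=C(\C)CC[C@@H]1C(C)=CC[C@@H]2C(C)(C)C(=O)C(O)=C[C@@]12C | intermediate
33 | 3-oxo-2-(triethylsilyloxy)labda-1,7,13E-trien-15-yl acetate | CC(=O)OC/C=C(\C)CC[C@@H]1C(C)=CC[C@@H]2C(C)(C)C(=O)C(O[Si](CC)(CC)CC)=C[C@@]12C | intermediate
34 | 3-hydroxy-2-(triethylsilyloxy)labda-1,7,13E-trien-15-yl acetate (3-OH syn to C20) | CC(=O)OC/C=C(\C)CC[C@@H]1C(C)=CC[C@@H]2C(C)(C)[C@H](O)C(O[Si](CC)(CC)CC)=C[C@@]12C | intermediate
35 | (3S,5S,9R,10S)-3-hydroxy-2-oxolabda-7,13E-dien-15-yl acetate (CNP0164008.1) | CC(=O)OC/C=C(\C)CC[C@@H]1C(C)=CC[C@@H]2C(C)(C)[C@H](O)C(=O)C[C@@]12C | target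

**Step count**
Total: 21 steps. Longest linear sequence: 17 steps (steps 1–8 and 13–21); the side-chain branch (steps 9–12) joins at step 13.

**Steps most likely to fail**

Step 2. The doubly hindered pair may stall after the first C–C bond (conjugate addition without ring closure, or loss of the silyl group). Facial discrimination may erode if a higher temperature is needed, and the base equilibration at C5 may stop short of the trans isomer. The fallback sets out from 3 and 4 and returns at 5, and so at 6, by forming the two bonds separately. The same chiral cation is used only for the Mukaiyama–Michael addition of 3 to 4 (C1 to C10), and the silyl-transferred adduct, the 6-silyloxy cross-conjugated dienone F1, is isolated. Ring A is then closed by an intramolecular Mukaiyama–Michael addition (C5 of the silyl dienol ether onto C4 of the side-chain enone) under catalytic TBSOTf in CH2Cl2 at −78 °C, the silyl group passing from O6 to O2 to give 5. DBU is then applied as in step 2.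

Step 13. Addition to the C9 carbonyl, which lies between quaternary C10 and the methyl-bearing C8, may be too slow, so that γ-deprotonation at C6 or decay of the organometallic takes over. The fallback sets out from 15 and 21 and returns at 28. Enone 15 is γ-deprotonated on purpose (KN(SiMe3)2, then PhNTf2) to the 6,8-dien-9-yl triflate F2. Iodide 21 is converted (t-BuLi, then ZnCl2) into the alkylzinc chloride F3, and Negishi coupling (Pd(OAc)2, SPhos, THF–NMP) gives the 9-alkyl-6,8-diene F4. 1,4-Hydrogenation of the cisoid diene with (naphthalene)Cr(CO)3 under H2 should deliver both hydrogens to C6 and C9 from the face away from C20 and leave the C7=C8 bond, which is 28; the route continues at step 17.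

Step 4. The C6 hydroxyl of 7 is flanked by C20 and the axial C4 methyl, so acylation may fail or be overtaken by elimination or loss of the silyl enol ether under forcing conditions.

**Further compounds**
F1 | step 2 | 6-(tert-butyldimethylsilyloxy)-8,10-dimethyl-10-(4-methyl-2-oxopent-3-enyl)cyclohexa-5,7-dien-9-one (labdane numbering, Michael adduct) | O=C1C(C)=CC(O[Si](C)(C)C(C)(C)C)=C[C@@]1(C)CC(=O)C=C(C)C
F2 | step 13 | 2-(triethylsilyloxy)-3-(tert-butyldimethylsilyloxy)-6,8-dien-9-yl triflate | FC(F)(F)S(=O)(=O)OC1=C(C)C=C[C@@H]2C(C)(C)[C@@H](O[Si](C)(C)C(C)(C)C)[C@H](O[Si](CC)(CC)CC)C[C@@]12C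
F3 | step 13 | (E)-[3-methyl-5-(triisopropylsilyloxy)pent-3-enyl]zinc chloride | CC(C)[Si](OC/C=C(\C)CC[Zn]Cl)(C(C)C)C(C)C
F4 | step 13 | 2-(triethylsilyloxy)-3-(tert-butyldimethylsilyloxy)-15-(triisopropylsilyloxy)labda-6,8,13E-triene | CC(C)[Si](OC/C=C(\C)CCC1=C(C)C=C[C@@H]2C(C)(C)[C@@H](O[Si](C)(C)C(C)(C)C)[C@H](O[Si](CC)(CC)CC)C[C@@]12C)(C(C)C)C(C)C
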